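The ratio to follow is the cost: [starting material] charged over [target] found at 8.0 h. Starting material is charged in the smaller amount (10 mM against 11.0 mM of reagent in the second phase), so it is the limiting reagent by charge. Its ledger is simple: one unit of each cost is booked as target, and the rest of the cost stands elsewhere.

| flask | starting material | reagent in the second phase | protic impurity | remark | time | volume of the second phase over the first |
|---|---|---|---|---|---|---|
| blue | 10 mM | 11 mM | 5 mM | run made earlier |  |  |
| red | 10 mM | 11 mM | 7.5 mM | run made earlier |  |  |
| grey | 15 mM | 11 mM | 10 mM | run made earlier |  |  |
| flask | 10 mM | 11.0 mM | 10.0 mM |  | 8.0 h | 0.25 |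

| run | time / h | target / % |
|---|---|---|
| blue | 1.00 | 14.3 |
| blue | 3.00 | 24.4 |
| blue | 5.00 | 26.4 |
| blue | 8.00 | 29.4 |
| red | 1.00 | 12.2 |
| red | 3.00 | 21.8 |
| red | 5.00 | 23.3 |
| red | 8.00 | 24.2 |
| grey | 0.667 | 9.6 |
| grey | 1.33 | 15.5 |
| grey | 3.00 | 18.9 |
| grey | 8.00 | 22.5 |

(each reading ± 1 percentage point)

- in the second phase: reagent in the second phase; everything else is in the first
- charges count per volume of the first phase; a concentration in a rate is the amount of a species over the volume of its own phase; every rate counts per litre of the first phase
- the numbers in the tables scatter by 1 percentage point (one standard deviation)
- the earlier runs hold the two phases in the same ratio of volumes as the flask asked about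

- Sunday's: doubling the transfer coefficient of the reagent in the second phase, all else as stated
- Wednesday's: doubling the amount of reagent in the second phase, all else as stated

- amount of target at 8.0 h, in percent of the starting material charged
- the change that raises the amount of target at 8.0 h, in percent of the starting material charged most ("none" if none brings more than 2 percentage points) (Sunday's / Wednesday's / none)
- amount of target at 8.0 h, in percent of the starting material charged, after Sunday's

The blue and red runs differ in protic impurity and in nothing else that is charged, so their ledgers show what that impurity does to the cost at 8.00 h:

blue: 3.40

red: 4.13

The impurity price is the rise in cost per mM of protic impurity, with the other charges held: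

price = (red − blue) / (difference in [protic impurity]) = 0.292 mM⁻¹

This price is read from readings that scatter by 1 percentage point. My own reckoning takes the cost as a straight line in [protic impurity], which is an assumption and not a finding. The grey run, with another charge of starting material, stays out of that line. For the flask:

cost = 4.86, so [target] = 20.6% of the charge

The forecast gives 20.5%, and 22% after Sunday's. It names Wednesday's, on the ground that “Doubling the reagent nearly doubles the target”.

The flask gives 21.4%, and 21.8% after Sunday's. The best change is Wednesday's, which adds 8.1 points against 0.33 points for Sunday's.

    reagent in the reaction phase ⇌ reagent in the second phase, rate k1*([reagent in the reaction phase] - [reagent in the second phase]/K1) per volume of the first phase (partition coefficient = 0.520, kL = 1.30 × 10⁻⁴ s⁻¹)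
    starting material + reagent in the reaction phase → target (k = 0.00990 L mol⁻¹ s⁻¹)
    2 reagent in the reaction phase → homo dimer (k = 0.0200 L mol⁻¹ s⁻¹)
    starting material + protic impurity → quenched substrate (k = 0.0190 L mol⁻¹ s⁻¹)
    starting material + target → side product (k = 7.30 × 10⁻⁴ L mol⁻¹ s⁻¹)

The flask's cost is therefore 4.66. The flask's ledger at 8.00 h reads 5.24% starting material left, 21.4% target, 72.0% quenched substrate and 1.31% side product, a percentage in which each side product counts as two units of starting material. A neighbour charged with 17 mM of protic impurity, all else as in the flask, takes the same price: its cost comes to 6.91, which means 14.5% target. That neighbour gives 14.6%, with 84.7% of its charged starting material booked as quenched substrate at 8.00 h.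

Readings and results were computed with made-up constants; scatter was added.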